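**Plan**

1. Retrosynthetic cuts, in order: the C8–O ester and the C4 OH/OMe exchange; then, in one stroke, O–C7 and C5=C6 of the 2,5-dihydrofuran, which opens both the oxygen bridge and the ten-membered ring to a cyclohexene carrying a vinyl ketone arm (C2–C5) and a vinyl epoxide arm (C6–C9); then C3–C4 (aldol), C2=C3 (cross-metathesis), C7=C8 (Z-olefination) and C2/C9 (ketene [2+2], then cleavage of the cyclobutanone C2–C9 bond) back to (R)-α-phellandrene.
2. Forward ring order: cyclohexene from the chiral pool; a fused cyclobutanone as a temporary ring, cleaved into the two cis arms; an epoxide on the C10 arm; then the ten-membered carbocycle and the oxygen bridge are closed together; acylation and ketal hydrolysis come last.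
3. Enabling feature: the ring O–C4–C5=C6–C7 is the closed form of a cis enone whose C4 carbonyl oxygen lies over C7. C7 is fully substituted (no escape to a furan) and has the C8 oxygen as vicinal neighbour, so a C7–C8 epoxide can serve as the latent electrophile once C5=C6 exists.
4. Stereochemistry: C14 from the starting material; C1 and C10 from suprafacial ketene addition anti to isopropyl; C7 and C8 from a Sharpless epoxidation (C7 is then inverted by the C4 oxygen); C4 from the cis bridge; C3 by equilibration in the last step.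

Key step: step 16

Locants: bicyclo[8.4.0]tetradecane numbering of the target is used throughout. C1 and C10 are the ring-fusion carbons; C2–C9 are the other carbons of the ten-membered ring (C3 bears CO2Me, C4 the hemiketal OH, C5=C6 the alkene, C7 the methyl group, C8 the acyloxy group); C11(CH3)=C12, C13 and C14 (isopropyl) complete the cyclohexene. "C1 arm" and "C10 arm" are the two cis substituents on the cyclohexene, both trans to the C14 isopropyl group.

Assumption: C3 is epimerizable through the ring-opened β-keto ester, and the 3R configuration of the target is taken to be the thermodynamically preferred one; C3 is therefore drawn 3R from 22 on and is left to equilibrate in step 18.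

**Route**

Step 1
Reactants: 1 (R)-(−)-α-phellandrene
Product: 2 7,7-dichloro-5-methyl-2-(propan-2-yl)bicyclo[4.2.0]oct-4-en-8-one (cis-fused; four-membered ring anti to isopropyl; C8=O is C2 and CCl2 is C9 of the target)
Conditions: Cl3CCOCl, Zn (activated), Et2O, ultrasound, 15–20 °C
Reagents that add atoms: trichloroacetyl chloride, ClC(=O)C(Cl)(Cl)Cl
Why: Thermal [2+2] cycloaddition of dichloroketene generated in the flask takes place suprafacially on the disubstituted alkene of the diene, on the face anti to the C14 isopropyl group and with the carbonyl carbon bonding to the diene terminus, which sets C1 and C10 cis to each other and trans to isopropyl.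

Step 2
Reactants: 2 dichlorocyclobutanone
Product: 3 5-methyl-2-(propan-2-yl)bicyclo[4.2.0]oct-4-en-8-one (same configuration)
Conditions: Zn, AcOH, 23 → 60 °C
Reagents that add atoms: none
Why: Zinc reductive dehalogenation of the α,α-dichloroketone proceeds through the zinc enolate and should leave the ring-fusion stereocentres untouched.

Step 3
Reactants: 3 cyclobutanone
Product: 4 (E)-7-[(dimethylamino)methylidene]-5-methyl-2-(propan-2-yl)bicyclo[4.2.0]oct-4-en-8-one
Conditions: t-BuOCH(NMe2)2, PhMe, 60 °C
Reagents that add atoms: tert-butoxybis(dimethylamino)methane, CN(C)C(OC(C)(C)C)N(C)C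
Why: Bredereck aminomethylenation condenses the only methylene α-position of the ketone (C9) with the aminal ester and so introduces C8 as a vinylogous amide.

Step 4
Reactants: 4 enaminone
Product: 5 methyl 2-(2,2-dimethoxyethyl)-3-methyl-6-(propan-2-yl)cyclohex-3-ene-1-carboxylate (1,2-cis; 1,6-trans; C1 arm CO2Me; C10 arm CH2CH(OMe)2)
Conditions: p-TsOH·H2O, MeOH, 65 °C
Reagents that add atoms: methanol, CO
Why: Acid-promoted methanolysis of the strained 2-aminomethylene cyclobutanone is a retro-Claisen C–C cleavage (C2–C9) that should deliver the ester at C2 and, after methanolysis of the iminium ion, the dimethyl acetal at C8 without touching C1 or C10.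

Step 5
Reactants: 5 ester acetal
Product: 6 aldehyde acetal (C1 arm CHO; C10 arm CH2CH(OMe)2)
Conditions: i-Bu2AlH (1.1 equiv), CH2Cl2, −78 °C; aq. potassium sodium tartrate
Reagents that add atoms: none
Why: Half-reduction of the ester by the aluminium hydride at low temperature should stop at the tetrahedral aluminium hemiacetal, which gives the aldehyde on work-up while the acetal is inert.

Step 6
Reactants: 6 aldehyde acetal
Product: 7 vinyl acetal (C1 arm CH=CH2; C10 arm CH2CH(OMe)2)
Conditions: Ph3PCH3Br, KOtBu, THF, 0 °C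
Reagents that add atoms: methyltriphenylphosphonium bromide, C[P+](c1ccccc1)(c1ccccc1)c1ccccc1.[Br-]
Why: Wittig methylenation with the non-stabilized ylide is fast at 0 °C, which should convert the aldehyde into the vinyl group before C1 can epimerize.

Step 7
Reactants: 7 vinyl acetal
Product: 8 vinyl aldehyde (C1 arm CH=CH2; C10 arm CH2CHO)
Conditions: p-TsOH·H2O (cat.), acetone/H2O, 23 °C
Reagents that add atoms: water, O
Why: Mild acid-catalysed acetal hydrolysis should liberate the C8 aldehyde without affecting the isolated alkenes.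

Step 8
Reactants: 8 vinyl aldehyde; 9 ethyl 2-[bis(2,2,2-trifluoroethoxy)phosphoryl]propanoate
Product: 10 (Z)-enoate (C1 arm CH=CH2; C10 arm CH2–CH=C(CH3)–CO2Et with C9 and CO2Et cis)
Conditions: KN(SiMe3)2, 18-crown-6, THF, −78 °C
Reagents that add atoms: none
Why: Still–Gennari olefination with the trifluoroethyl phosphonate under dissociating conditions should give the (Z)-trisubstituted enoate by kinetic control.

Step 9
Reactants: 10 (Z)-enoate
Product: 11 (Z)-allylic alcohol (C1 arm CH=CH2; C10 arm CH2–CH=C(CH3)–CH2OH)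
Conditions: i-Bu2AlH (2.5 equiv), CH2Cl2, −78 → 0 °C; aq. potassium sodium tartrate
Reagents that add atoms: none
Why: 1,2-Reduction of the enoate by the aluminium hydride should give the allylic alcohol with the Z geometry retained.

Step 10
Reactants: 11 (Z)-allylic alcohol
Product: 12 (7R,8S)-epoxy alcohol (C1 arm CH=CH2; C10 arm CH2–C8H(–O–)C7(CH3)–CH2OH with C9 and CH2OH cis on the oxirane)
Conditions: Ti(OiPr)4, D-(−)-diethyl tartrate, t-BuOOH, 4 Å molecular sieves, CH2Cl2, −20 °C
Reagents that add atoms: tert-butyl hydroperoxide, CC(C)(C)OO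
Why: Sharpless asymmetric epoxidation is directed by the allylic hydroxyl, so only the C7=C8 alkene should react, and the D-(−)-tartrate ligand delivers oxygen to the face that gives the 7R,8S epoxide (reagent control).

Step 11
Reactants: 12 epoxy alcohol; 13 methyl acrylate
Product: 14 enoate epoxy alcohol (C1 arm (E)-CH=CH–CO2Me; C10 arm as in 12)
Conditions: 13 (excess), second-generation Grubbs catalyst (H2IMes)(PCy3)Cl2Ru(=CHPh) (cat.), CH2Cl2, 40 °C
Reagents that add atoms: none
Why: Olefin cross-metathesis between the terminal vinyl group and the electron-poor acrylate should give the (E)-enoate (C2=C3), the trisubstituted ring alkene and the epoxide being spectators.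

Step 12
Reactants: 14 enoate epoxy alcohol
Product: 15 epoxy aldehyde (C1 arm (E)-CH=CH–CO2Me; C10 arm CH2–C8H(–O–)C7(CH3)–CHO; same spatial arrangement as 12)
Conditions: Dess–Martin periodinane, pyridine, CH2Cl2, 0 → 23 °C
Reagents that add atoms: none
Why: Dess–Martin oxidation under pyridine buffering should convert the primary epoxy alcohol into the epoxy aldehyde, which has no α-hydrogen and cannot epimerize.

Step 13
Reactants: 15 epoxy aldehyde
Product: 16 vinyl epoxide enoate (C1 arm (E)-CH=CH–CO2Me; C10 arm CH2–C8H(–O–)C7(CH3)–CH=CH2; 7R,8S)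
Conditions: Ph3PCH3Br, KN(SiMe3)2, THF, −78 → 0 °C
Reagents that add atoms: methyltriphenylphosphonium bromide, C[P+](c1ccccc1)(c1ccccc1)c1ccccc1.[Br-]
Why: Wittig methylenation of the aldehyde should be much faster than any addition of the ylide to the enoate and gives the vinyl epoxide.

Step 14
Reactants: 16 vinyl epoxide enoate; 17 acrolein
Product: 19 β-hydroxy ester (C1 arm CH2–CH(CO2Me)–CH(OH)–CH=CH2 as a C3/C4 diastereomer mixture; C10 arm as in 16), via lithium enolate 18 (not isolated)
Conditions: LiBH(s-Bu)3, THF, −78 °C; then 17, −78 °C; AcOH quench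
Reagents that add atoms: none
Why: Conjugate hydride addition of the bulky borohydride to the enoate generates the ester enolate regiospecifically and its aldol addition to acrolein (tandem conjugate reduction–aldol) builds C3–C4; the configuration at C3 and C4 is immaterial because C4 is oxidized next and C3 is equilibrated later.

Step 15
Reactants: 19 β-hydroxy ester
Product: 20 vinyl β-keto ester (C1 arm CH2–CH(CO2Me)–CO–CH=CH2 with labile C3; C10 arm as in 16)
Conditions: Dess–Martin periodinane, pyridine, CH2Cl2, 0 °C; used at once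
Reagents that add atoms: none
Why: Dess–Martin oxidation of the allylic β-hydroxy ester should give the α-substituted vinyl β-keto ester under non-basic conditions that spare the vinyl epoxide.

Step 16
Reactants: 20 vinyl β-keto ester
Product: 22 methyl (1R,3R,4R,7S,8S,10R,14R)-4,7-epoxy-8-hydroxy-4-methoxy-7,11-dimethyl-14-(propan-2-yl)bicyclo[8.4.0]tetradeca-5,11-diene-3-carboxylate, via Z-enone epoxide 21 (not isolated)
Conditions: second-generation Hoveyda–Grubbs catalyst (H2IMes)Cl2Ru(=CH-C6H4-2-OiPr) (cat.), PhMe (1 mM), 80 °C; then PPTS (cat.), MeOH, 23 °C, same flask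
Reagents that add atoms: methanol, CO
Why: Ring-closing metathesis joins the two terminal alkenes (C5=C6, loss of ethylene) to the ten-membered Z enone 21, whose C4 carbonyl oxygen lies over C7; after acidification this oxygen opens the C7–C8 epoxide at its tertiary allylic carbon with inversion (O–C7) and methanol captures the cyclic oxocarbenium ion at C4. The closest known reaction types are ring-closing metathesis to medium-ring enones and the acid-mediated cyclization of γ,δ-epoxy ketones to cyclic ketals. The carbocycle closes by metathesis between two arms held cis on the cyclohexene, and the dihydrofuran closes 5-exo-tet with respect to the breaking C7–O bond. C7 is set by inversion of the reagent-controlled epoxide (7R to 7S), C8 is untouched, C4 is fixed because the one-atom oxygen bridge can span the ten-membered ring only with C3 and C8 cis on the five-membered ring, and C3 is drawn as in the target (see assumption). The step needs Z geometry at C5=C6, which the strain of an E enone in this ring and the drain of the Z isomer into the bicycle should favour, and it needs attack at C7 rather than C8, which the tertiary allylic character of C7 and the five- over six-membered ring size secure. The trisubstituted C11=C12 alkene is inert to the catalyst, and methanol as solvent at 23 °C should keep C4 as the ketal rather than the C3=C4 enol ether, which the last step would rehydrate in any case.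

Step 17
Reactants: 22 hydroxy methyl ketal; 23 (E)-3-(1-methyl-1H-imidazol-4-yl)prop-2-enoic acid
Product: 25 8-O-[(E)-3-(1-methyl-1H-imidazol-4-yl)prop-2-enoyl] ester of 22, via mixed anhydride 24 (not isolated)
Conditions: 23, 2,4,6-trichlorobenzoyl chloride, Et3N, THF, 23 °C; then 22, DMAP, PhMe, 60 °C
Reagents that add atoms: none
Why: Yamaguchi esterification through the mixed anhydride should acylate the secondary C8 hydroxyl, the only free hydroxyl, while the ketal masks C4 and prevents enolization at C3.

Step 18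
Reactants: 25 urocanate methyl ketal
Product: 26 methyl (1R,3R,4R,7S,8S,10R,14R)-4,7-epoxy-4-hydroxy-7,11-dimethyl-8-{[(E)-3-(1-methyl-1H-imidazol-4-yl)prop-2-enoyl]oxy}-14-(propan-2-yl)bicyclo[8.4.0]tetradeca-5,11-diene-3-carboxylate (target)
Conditions: (+)-camphor-10-sulfonic acid (1.2 equiv), CH2Cl2/H2O, 23 °C
Reagents that add atoms: water, O
Why: Acid-catalysed ketal hydrolysis through the cyclic oxocarbenium ion should give the hemiketal, and reversible opening to the β-keto ester under these conditions lets C3 settle in its preferred configuration.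

**Compound list**

1 | (R)-(−)-α-phellandrene, (5R)-2-methyl-5-(propan-2-yl)cyclohexa-1,3-diene | CC1=CC[C@H](C(C)C)C=C1 | starting material
2 | 7,7-dichloro-5-methyl-2-(propan-2-yl)bicyclo[4.2.0]oct-4-en-8-one (cis-fused, four-membered ring anti to isopropyl) | O=C1[C@@H]2[C@@H](C(C)C)CC=C(C)[C@@H]2C1(Cl)Cl | intermediate
3 | 5-methyl-2-(propan-2-yl)bicyclo[4.2.0]oct-4-en-8-one (same configuration) | O=C1[C@@H]2[C@@H](C(C)C)CC=C(C)[C@@H]2C1 | intermediate
4 | (E)-7-[(dimethylamino)methylidene]-5-methyl-2-(propan-2-yl)bicyclo[4.2.0]oct-4-en-8-one | O=C1[C@@H]2[C@@H](C(C)C)CC=C(C)[C@@H]2/C1=C\N(C)C | intermediate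
5 | methyl 2-(2,2-dimethoxyethyl)-3-methyl-6-(propan-2-yl)cyclohex-3-ene-1-carboxylate (1,2-cis; 1,6-trans) | COC(=O)[C@@H]1[C@@H](C(C)C)CC=C(C)[C@@H]1CC(OC)OC | intermediate
6 | aldehyde acetal (C1 arm CHO; C10 arm CH2CH(OMe)2) | O=C[C@@H]1[C@@H](C(C)C)CC=C(C)[C@@H]1CC(OC)OC | intermediate
7 | vinyl acetal (C1 arm CH=CH2; C10 arm CH2CH(OMe)2) | C=C[C@@H]1[C@@H](C(C)C)CC=C(C)[C@@H]1CC(OC)OC | intermediate
8 | vinyl aldehyde (C1 arm CH=CH2; C10 arm CH2CHO) | C=C[C@@H]1[C@@H](C(C)C)CC=C(C)[C@@H]1CC=O | intermediate
9 | ethyl 2-[bis(2,2,2-trifluoroethoxy)phosphoryl]propanoate | CCOC(=O)C(C)P(=O)(OCC(F)(F)F)OCC(F)(F)F | starting material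
10 | (Z)-enoate (C1 arm CH=CH2; C10 arm CH2–CH=C(CH3)–CO2Et) | C=C[C@@H]1[C@@H](C(C)C)CC=C(C)[C@@H]1C/C=C(/C)C(=O)OCC | intermediate
11 | (Z)-allylic alcohol (C1 arm CH=CH2; C10 arm CH2–CH=C(CH3)–CH2OH) | C=C[C@@H]1[C@@H](C(C)C)CC=C(C)[C@@H]1C/C=C(/C)CO | intermediate
12 | (7R,8S)-epoxy alcohol (C1 arm CH=CH2; C10 arm CH2–C8H(–O–)C7(CH3)–CH2OH) | C=C[C@@H]1[C@@H](C(C)C)CC=C(C)[C@@H]1C[C@@H]2O[C@]2(C)CO | intermediate
13 | methyl acrylate | C=CC(=O)OC | starting material
14 | enoate epoxy alcohol (C1 arm (E)-CH=CH–CO2Me; C10 arm as in 12) | COC(=O)/C=C/[C@@H]1[C@@H](C(C)C)CC=C(C)[C@@H]1C[C@@H]2O[C@]2(C)CO | intermediate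
15 | epoxy aldehyde (C1 arm (E)-CH=CH–CO2Me; C10 arm CH2–C8H(–O–)C7(CH3)–CHO) | COC(=O)/C=C/[C@@H]1[C@@H](C(C)C)CC=C(C)[C@@H]1C[C@@H]2O[C@]2(C)C=O | intermediate
16 | vinyl epoxide enoate (C1 arm (E)-CH=CH–CO2Me; C10 arm CH2–C8H(–O–)C7(CH3)–CH=CH2, 7R,8S) | COC(=O)/C=C/[C@@H]1[C@@H](C(C)C)CC=C(C)[C@@H]1C[C@@H]2O[C@]2(C)C=C | intermediate
17 | acrolein | C=CC=O | starting material
18 | lithium enolate of the saturated methyl ester derived from 16 (enolate geometry not defined) | COC(O[Li])=CC[C@@H]1[C@@H](C(C)C)CC=C(C)[C@@H]1C[C@@H]2O[C@]2(C)C=C | intermediate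
19 | β-hydroxy ester (C1 arm CH2–CH(CO2Me)–CH(OH)–CH=CH2, C3/C4 mixture; C10 arm as in 16) | C=CC(O)C(C(=O)OC)C[C@@H]1[C@@H](C(C)C)CC=C(C)[C@@H]1C[C@@H]2O[C@]2(C)C=C | intermediate
20 | vinyl β-keto ester (C1 arm CH2–CH(CO2Me)–CO–CH=CH2, C3 labile; C10 arm as in 16) | C=CC(=O)C(C(=O)OC)C[C@@H]1[C@@H](C(C)C)CC=C(C)[C@@H]1C[C@@H]2O[C@]2(C)C=C | intermediate
21 | methyl (5Z)-7,8-epoxy-7,11-dimethyl-4-oxo-14-(propan-2-yl)bicyclo[8.4.0]tetradeca-5,11-diene-3-carboxylate (7R,8S; C3 labile) | COC(=O)C1C[C@@H]2[C@@H](C(C)C)CC=C(C)[C@@H]2C[C@@H]3O[C@]3(C)/C=C\C1=O | intermediate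
22 | methyl (1R,3R,4R,7S,8S,10R,14R)-4,7-epoxy-8-hydroxy-4-methoxy-7,11-dimethyl-14-(propan-2-yl)bicyclo[8.4.0]tetradeca-5,11-diene-3-carboxylate | COC(=O)[C@@H]1C[C@@H]2[C@@H](C(C)C)CC=C(C)[C@@H]2C[C@H](O)[C@]2(C)C=C[C@@]1(OC)O2 | intermediate
23 | (E)-3-(1-methyl-1H-imidazol-4-yl)prop-2-enoic acid (N-methylurocanic acid) | OC(=O)/C=C/c1cn(C)cn1 | starting material
24 | mixed anhydride of 23 and 2,4,6-trichlorobenzoic acid | Cn1cnc(/C=C/C(=O)OC(=O)c2c(Cl)cc(Cl)cc2Cl)c1 | intermediate
25 | 8-O-[(E)-3-(1-methyl-1H-imidazol-4-yl)prop-2-enoyl] ester of 22 | COC(=O)[C@@H]1C[C@@H]2[C@@H](C(C)C)CC=C(C)[C@@H]2C[C@H](OC(=O)/C=C/c2cn(C)cn2)[C@]2(C)C=C[C@@]1(OC)O2 | intermediate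
26 | methyl (1R,3R,4R,7S,8S,10R,14R)-4,7-epoxy-4-hydroxy-7,11-dimethyl-8-{[(E)-3-(1-methyl-1H-imidazol-4-yl)prop-2-enoyl]oxy}-14-(propan-2-yl)bicyclo[8.4.0]tetradeca-5,11-diene-3-carboxylate | COC(=O)[C@@H]1C[C@@H]2[C@@H](C(C)C)CC=C(C)[C@@H]2C[C@H](OC(=O)/C=C/c2cn(C)cn2)[C@]2(C)C=C[C@@]1(O)O2 | target

Total step count: 18. Longest linear sequence: 18 steps (from 1).

**Steps most likely to fail**

Step 16. Initiation is slow at both alkenes (an enone and a vinyl group on a fully substituted epoxide carbon), so oligomerization or decay of the vinyl β-keto ester may outrun ring closure. Fallback, setting out from 19 and returning at 22: the two bond formations are separated. Silylation of 19 (Et3SiCl, imidazole, DMF) should give the triethylsilyl ether F1, which lacks the acidic, chelating keto ester and offers an ordinary allylic ether alkene for initiation. Ring-closing metathesis (second-generation Grubbs catalyst (H2IMes)(PCy3)Cl2Ru(=CHPh), CH2Cl2, 40 °C, 1 mM) should then give the ten-membered (Z)-allylic silyl ether F2. Buffered desilylation (HF·pyridine, pyridine, THF, 0 °C) would give the allylic alcohol F3, which is oxidized at once (Dess–Martin periodinane, pyridine, CH2Cl2) to enone 21; PPTS in MeOH then converts 21 into 22.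

Step 14. Hydride may be delivered 1,2 to the ester or may open the vinyl epoxide, and the aldolate may undergo retro-aldol cleavage while acrolein oligomerizes. Fallback, setting out from 16 and returning at 19: reduction and C–C bond formation are separated. Conjugate reduction of 16 with the copper hydride [(Ph3P)CuH]6 (PhMe, 23 °C), which tolerates epoxides, should give the saturated ester F4. Deprotonation with LiN(i-Pr)2 (THF, −78 °C) regenerates enolate 18, and addition of 17 gives 19.

Step 17. Acylation of the C8 carbinol, flanked by the quaternary C7, by the bulky and poorly soluble mixed anhydride may stall, and forcing conditions may cost the ketal. Fallback, setting out from 22 and returning at 25: the side chain is built on the oxygen. Esterification of 22 with the small 2-(diethoxyphosphoryl)acetic acid (DCC, DMAP, CH2Cl2) should give the phosphonoacetate F5. A Horner–Wadsworth–Emmons reaction with 1-methyl-1H-imidazole-4-carbaldehyde (LiCl, DBU, MeCN) then gives the (E)-urocanate 25.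

Further compounds
F1 | step 16 | triethylsilyl ether of 19 (C4–OSiEt3) | C=CC(O[Si](CC)(CC)CC)C(C(=O)OC)C[C@@H]1[C@@H](C(C)C)CC=C(C)[C@@H]1C[C@@H]2O[C@]2(C)C=C
F2 | step 16 | methyl (5Z)-7,8-epoxy-7,11-dimethyl-14-(propan-2-yl)-4-(triethylsilyloxy)bicyclo[8.4.0]tetradeca-5,11-diene-3-carboxylate (7R,8S) | COC(=O)C1C[C@@H]2[C@@H](C(C)C)CC=C(C)[C@@H]2C[C@@H]3O[C@]3(C)/C=C\C1O[Si](CC)(CC)CC
F3 | step 16 | methyl (5Z)-7,8-epoxy-4-hydroxy-7,11-dimethyl-14-(propan-2-yl)bicyclo[8.4.0]tetradeca-5,11-diene-3-carboxylate (7R,8S) | COC(=O)C1C[C@@H]2[C@@H](C(C)C)CC=C(C)[C@@H]2C[C@@H]3O[C@]3(C)/C=C\C1O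
F4 | step 14 | saturated methyl ester (C1 arm CH2CH2CO2Me; C10 arm as in 16) | COC(=O)CC[C@@H]1[C@@H](C(C)C)CC=C(C)[C@@H]1C[C@@H]2O[C@]2(C)C=C
F5 | step 17 | 8-O-[2-(diethoxyphosphoryl)acetyl] ester of 22 | COC(=O)[C@@H]1C[C@@H]2[C@@H](C(C)C)CC=C(C)[C@@H]2C[C@H](OC(=O)CP(=O)(OCC)OCC)[C@]2(C)C=C[C@@]1(OC)O2
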